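- The noon run, with [reagent in the second phase] at 2.6 M, reads less target at 60.0 min than at 30.0 min: 34.6% against 43.0%. The dusk run, with 0.99 M, stays flat at its last two readings, so I look for the crossing where using target overtakes making it.

| flask | starting material | reagent in the second phase | remark | time | volume of the second phase over the first |
|---|---|---|---|---|---|
| dusk | 0.96 M | 0.99 M | run made earlier |  |  |
| noon | 0.96 M | 2.6 M | run made earlier |  |  |
| winter | 0.82 M | 1.44 M | run made earlier |  |  |
| ash | 0.60 M | 3.00 M |  | 1.5 h | 2.0 |
| maple | 0.96 M | 1.44 M |  | 1.0 h | 2.0 |

| dusk: time / min | dusk: target / % | noon: time / min | noon: target / % | winter: time / min | winter: target / % |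
|---|---|---|---|---|---|
| 8.00 | 5.5 | 15.0 | 28.9 | 5.00 | 4.5 |
| 20.0 | 16.7 | 30.0 | 43.0 | 12.0 | 14.8 |
| 40.0 | 23.1 | 50.0 | 38.9 | 25.0 | 27.8 |
| 60.0 | 23.0 | 60.0 | 34.6 | 60.0 | 30.0 |

(scatter of a reading: 0.5 percentage points)

- which of the two ends with the higher amount of target, in percent of the starting material charged ("neither" if they lie within 2 percentage points) (ash / maple / neither)
- target at the end, in percent of the starting material charged, ash
- target at the end, in percent of the starting material charged, maple

- in the second phase: reagent in the second phase; everything else is in the first
- charges count per volume of the first phase; a concentration in a rate is the amount of a species over the volume of its own phase; every rate counts per litre of the first phase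
- the numbers in the tables scatter with a standard deviation of 0.5 percentage points
- the earlier runs hold the two phases in the same ratio of volumes as the flask asked about

- I carry the tail rate, the fractional fall of target per minute past that crossing, which I read from the last two noon readings as 0.0117 min⁻¹. Any target still being made slows this fall, so I take it as the slow extreme.
- For the fast extreme, I suppose that making at dusk's flat top, where making equals using, matches dusk's early rise. That gives 0.0404 min⁻¹, a first-order loss of target.
- I take ash, charged with more [reagent in the second phase] than noon, to be past its crossing at 1.5 h. Borrowing noon's highest reading and its time as a rough start, I get 21.3% for ash at 1.5 h on the slow extreme and 3.81% on the fast one, and I expect ash between them.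
- Maple has the [starting material] of dusk and noon, and its [reagent in the second phase] lies between theirs. Their readings at 60.0 min are 23.0% and 34.6%, and interpolating gives me 26.2%. Even dusk's reading stands above my slow-extreme estimate for ash, so I choose maple.
- The forecast also says maple, with 10% for ash and 27% for maple: “Final yield then depends mainly on the reagent to starting material ratio”.

    reagent in the reaction phase ⇌ reagent in the second phase, rate k1*([reagent in the reaction phase] - [reagent in the second phase]/K1) per volume of the first phase (partition coefficient = 1.30, kL = 0.00160 s⁻¹)
    starting material + reagent in the reaction phase → target (k = 0.00161 M⁻¹ s⁻¹)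
    target → over-reaction product (k = 4.69 × 10⁻⁴ s⁻¹)

- Ash ends at 16.2% and maple at 28.4%, so maple holds more. At the end ash keeps 0.537% of its starting material, less than the 32.6% in maple. Ash holds 44.1% target at 0.750 h. The tail rate over the remaining 45.0 min would leave 26.0% in ash, more than ash holds, which is 16.2%.

(The readings were computed on assumed constants; the scatter is artificial.)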